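**Retrosynthetic overview**
- The target is 5-hydroxy-7-methoxy-3,6,8-triprenyl-2-(2,4,5-trihydroxyphenyl)chromen-4-one. Ring C is opened at O1–C2 (cyclodehydration), at C3–CH2 (enolate prenylation) and at C2–C3 (Baker–Venkataraman acyl transfer). This leaves a ring A acetophenone and a MOM-protected ring B benzoic acid.
- The strategy rests on ring A: the prenyl groups on C6 and C8 flank C7–OMe, and each sits ortho to an oxygen (C5–OH and O1). Before ring C exists, this pattern is mirror-symmetric about the C4a···C7 axis.
- Both ring A C–CH2 bonds are therefore made at once, by a twofold ortho-Claisen rearrangement of the bis(1,1-dimethylallyl) ether of 2,6-dihydroxy-4-methoxyacetophenone.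
- Ring order: ring A (from phloroacetophenone) and ring B (from 2,4,5-trihydroxybenzaldehyde) are bought. Ring C is the only ring formed, in the last step.

Key step: step 4

Remark on the chemistry: the 1,3-diketones 14 and 16 are written in the open diketo form; their enol and ring-closed 2-hydroxychromanone tautomers are taken as equivalent for the steps that follow.

**Step 1**
Reactants: 1 2,4,6-trihydroxyacetophenone
Product: 2 2,6-dihydroxy-4-methoxyacetophenone
Conditions: Me2SO4 (1.0 equiv), K2CO3 (1.0 equiv), acetone, reflux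
Reagents that add atoms: dimethyl sulfate, COS(=O)(=O)OC
Why: Williamson-type O-methylation, in which the 4-hydroxyl (para to the acetyl group, not hydrogen-bonded to it and the most acidic) should react first with one equivalent of the methylating agent.

**Step 2**
Reactants: 2 2,6-dihydroxy-4-methoxyacetophenone; 3 3-chloro-3-methylbut-1-yne
Product: 4 4-methoxy-2,6-bis(2-methylbut-3-yn-2-yloxy)acetophenone
Conditions: 3 (4 equiv), DBU (4.4 equiv), CuCl2·2H2O (2 mol%), MeCN, 0 °C → rt, Ar
Reagents that add atoms: none
Why: Copper-catalysed propargylic etherification of phenoxides with a tertiary propargylic chloride is the standard route to aryl 1,1-dimethylpropargyl ethers, and excess chloride and amidine base should carry the second, hydrogen-bonded hydroxyl through as well.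

**Step 3**
Reactants: 4 4-methoxy-2,6-bis(2-methylbut-3-yn-2-yloxy)acetophenone
Product: 5 4-methoxy-2,6-bis(2-methylbut-3-en-2-yloxy)acetophenone
Conditions: H2 (1 atm), 5% Pd/CaCO3 poisoned with Pb(OAc)2, quinoline, EtOAc, rt, stopped after uptake of 2 equiv H2
Reagents that add atoms: none
Why: Partial hydrogenation of a terminal alkyne on lead-poisoned palladium stops at the vinyl group, and the aryl ketone and the tertiary ethers are inert to it.

**Step 4**
Reactants: 5 4-methoxy-2,6-bis(2-methylbut-3-en-2-yloxy)acetophenone
Product: 9 2,6-dihydroxy-4-methoxy-3,5-bis(3-methylbut-2-enyl)acetophenone, via first ortho-dienone 6 (not isolated), via mono-rearranged phenol 7 (not isolated), via second ortho-dienone 8 (not isolated)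
Conditions: PhNEt2 (degassed), 130 °C, Ar; cold 1 M HCl wash on work-up
Reagents that add atoms: none
Why: Each tertiary allyl aryl ether undergoes a concerted, chair-like ortho-Claisen ([3,3] sigmatropic) rearrangement in which the terminal CH2 of the 1,1-dimethylallyl group bonds to the free ortho ring carbon while the O–C(CH3)2 bond breaks, so allylic transposition delivers the linear prenyl group (dienone 6, then 8), and each dienone, which carries a ring C–H, enolises to the phenol (7, then 9). The closest known reaction type is the aromatic Claisen rearrangement of 1,1-dimethylallyl aryl ethers to ortho-prenylphenols, which runs at moderate temperature because the breaking C–O bond is tertiary. No ring is closed and no stereocentre remains, since the sp3 carbon of each dienone is lost on enolisation. The step needs site selectivity and clean twofold conversion: the acetyl-bearing carbon blocks one ortho position of each ether, so migration can only reach the two carbons flanking the methoxy group, and either order of events converges on the same hexasubstituted arene. Enolisation of the C–H dienone, helped by the amine solvent, should outrun a Cope shift to the para carbon, and the basic medium suppresses ionisation of the tertiary ether to phenol and isoprene as well as acid-catalysed chroman formation.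

**Step 5**
Reactants: 10 2,4,5-trihydroxybenzaldehyde
Product: 11 2,4,5-tris(methoxymethoxy)benzaldehyde
Conditions: MOMCl (4.5 equiv), i-Pr2NEt (6 equiv), CH2Cl2, 0 °C → rt, Ar
Reagents that add atoms: chloromethyl methyl ether, COCCl
Why: O-alkylation of the phenols with an α-chloro ether (MOM acetal formation) under an amine base, run under argon so that the oxidation-prone hydroxyquinol is capped before it meets air.

**Step 6**
Reactants: 11 2,4,5-tris(methoxymethoxy)benzaldehyde
Product: 12 2,4,5-tris(methoxymethoxy)benzoic acid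
Conditions: NaClO2, NaH2PO4, 2-methylbut-2-ene, t-BuOH/H2O, rt
Reagents that add atoms: sodium chlorite, [Na+].[O-]Cl=O
Why: Pinnick oxidation converts the aryl aldehyde into the acid at buffered pH that MOM acetals tolerate, while the alkene scavenger traps HOCl before it can chlorinate the electron-rich ring.

**Step 7**
Reactants: 9 2,6-dihydroxy-4-methoxy-3,5-bis(3-methylbut-2-enyl)acetophenone; 12 2,4,5-tris(methoxymethoxy)benzoic acid
Product: 13 2-acetyl-3-hydroxy-5-methoxy-4,6-bis(3-methylbut-2-enyl)phenyl 2,4,5-tris(methoxymethoxy)benzoate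
Conditions: DCC (1.1 equiv), DMAP (0.2 equiv), CH2Cl2, 0 °C → rt; 9 in slight excess (1.2 equiv)
Reagents that add atoms: none
Why: Steglich esterification avoids an acid chloride that would endanger the ortho-MOM ether, and after the first acylation the remaining hydroxyl is locked in a hydrogen bond to the acetyl group and flanked by a prenyl group, so a second acylation should be slow.

**Step 8**
Reactants: 13 2-acetyl-3-hydroxy-5-methoxy-4,6-bis(3-methylbut-2-enyl)phenyl 2,4,5-tris(methoxymethoxy)benzoate
Product: 14 1-[2,6-dihydroxy-4-methoxy-3,5-bis(3-methylbut-2-enyl)phenyl]-3-[2,4,5-tris(methoxymethoxy)phenyl]propane-1,3-dione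
Conditions: LiN(SiMe3)2 (3.5 equiv), THF, −78 °C → rt; aq NH4Cl
Reagents that add atoms: none
Why: Baker–Venkataraman rearrangement, in which the methyl ketone enolate attacks the neighbouring aryl ester through a six-membered cyclic intermediate and the acyl group moves from oxygen to carbon, with the excess non-nucleophilic base covering the free phenol and the acidic diketone product.

**Step 9**
Reactants: 14 1-[2,6-dihydroxy-4-methoxy-3,5-bis(3-methylbut-2-enyl)phenyl]-3-[2,4,5-tris(methoxymethoxy)phenyl]propane-1,3-dione; 15 prenyl bromide (1-bromo-3-methylbut-2-ene)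
Product: 16 1-[2,6-dihydroxy-4-methoxy-3,5-bis(3-methylbut-2-enyl)phenyl]-2-(3-methylbut-2-enyl)-3-[2,4,5-tris(methoxymethoxy)phenyl]propane-1,3-dione (racemic at C2; this centre is lost in step 10)
Conditions: 15 (1.05 equiv), K2CO3 (1.2 equiv), acetone, 0 °C → rt, Ar
Reagents that add atoms: none
Why: SN2 C-alkylation of the 1,3-diketone enolate, the softest carbon nucleophile present, with an allylic bromide, run at low temperature with one equivalent of electrophile so that the hindered, hydrogen-bonded phenols and base-induced ring closure do not compete.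

**Step 10**
Reactants: 16 1-[2,6-dihydroxy-4-methoxy-3,5-bis(3-methylbut-2-enyl)phenyl]-2-(3-methylbut-2-enyl)-3-[2,4,5-tris(methoxymethoxy)phenyl]propane-1,3-dione
Product: 18 5-hydroxy-7-methoxy-3,6,8-tris(3-methylbut-2-enyl)-2-(2,4,5-trihydroxyphenyl)chromen-4-one, via tris-MOM flavone 17 (not isolated)
Conditions: 3 M aq HCl/MeOH (1:4), 50 °C, degassed, Ar
Reagents that add atoms: none
Why: Acid-catalysed cyclodehydration, in which the free ring A phenol closes onto the ring B ketone (6-exo-trig hemiketal formation, then loss of water) while the 2'-oxygen is still masked, fixes the ring C regiochemistry, and the slower acid methanolysis of the three MOM acetals then follows under conditions mild enough for ortho-prenylphenols.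

**Compound list**
1 | 2,4,6-trihydroxyacetophenone | CC(=O)c1c(O)cc(O)cc1O | starting material
2 | 2,6-dihydroxy-4-methoxyacetophenone | CC(=O)c1c(O)cc(OC)cc1O | intermediate
3 | 3-chloro-3-methylbut-1-yne | CC(C)(Cl)C#C | starting material
4 | 4-methoxy-2,6-bis(2-methylbut-3-yn-2-yloxy)acetophenone | CC(=O)c1c(OC(C)(C)C#C)cc(OC)cc1OC(C)(C)C#C | intermediate
5 | 4-methoxy-2,6-bis(2-methylbut-3-en-2-yloxy)acetophenone | CC(=O)c1c(OC(C)(C)C=C)cc(OC)cc1OC(C)(C)C=C | intermediate
6 | 2-acetyl-5-methoxy-3-(2-methylbut-3-en-2-yloxy)-6-(3-methylbut-2-enyl)cyclohexa-2,4-dien-1-one (racemic, transient) | CC(=O)C1=C(OC(C)(C)C=C)C=C(OC)C(CC=C(C)C)C1=O | intermediate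
7 | 2-hydroxy-4-methoxy-6-(2-methylbut-3-en-2-yloxy)-3-(3-methylbut-2-enyl)acetophenone | CC(=O)c1c(O)c(CC=C(C)C)c(OC)cc1OC(C)(C)C=C | intermediate
8 | 2-acetyl-3-hydroxy-5-methoxy-4,6-bis(3-methylbut-2-enyl)cyclohexa-2,4-dien-1-one (racemic, transient) | CC(=O)C1=C(O)C(CC=C(C)C)=C(OC)C(CC=C(C)C)C1=O | intermediate
9 | 2,6-dihydroxy-4-methoxy-3,5-bis(3-methylbut-2-enyl)acetophenone | CC(=O)c1c(O)c(CC=C(C)C)c(OC)c(CC=C(C)C)c1O | intermediate
10 | 2,4,5-trihydroxybenzaldehyde | O=Cc1cc(O)c(O)cc1O | starting material
11 | 2,4,5-tris(methoxymethoxy)benzaldehyde | O=Cc1cc(OCOC)c(OCOC)cc1OCOC | intermediate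
12 | 2,4,5-tris(methoxymethoxy)benzoic acid | OC(=O)c1cc(OCOC)c(OCOC)cc1OCOC | intermediate
13 | 2-acetyl-3-hydroxy-5-methoxy-4,6-bis(3-methylbut-2-enyl)phenyl 2,4,5-tris(methoxymethoxy)benzoate | CC(=O)c1c(O)c(CC=C(C)C)c(OC)c(CC=C(C)C)c1OC(=O)c1cc(OCOC)c(OCOC)cc1OCOC | intermediate
14 | 1-[2,6-dihydroxy-4-methoxy-3,5-bis(3-methylbut-2-enyl)phenyl]-3-[2,4,5-tris(methoxymethoxy)phenyl]propane-1,3-dione | COc1c(CC=C(C)C)c(O)c(C(=O)CC(=O)c2cc(OCOC)c(OCOC)cc2OCOC)c(O)c1CC=C(C)C | intermediate
15 | prenyl bromide (1-bromo-3-methylbut-2-ene) | CC(C)=CCBr | starting material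
16 | 1-[2,6-dihydroxy-4-methoxy-3,5-bis(3-methylbut-2-enyl)phenyl]-2-(3-methylbut-2-enyl)-3-[2,4,5-tris(methoxymethoxy)phenyl]propane-1,3-dione (racemic) | COc1c(CC=C(C)C)c(O)c(C(=O)C(CC=C(C)C)C(=O)c2cc(OCOC)c(OCOC)cc2OCOC)c(O)c1CC=C(C)C | intermediate
17 | 5-hydroxy-7-methoxy-3,6,8-tris(3-methylbut-2-enyl)-2-[2,4,5-tris(methoxymethoxy)phenyl]chromen-4-one | COc1c(CC=C(C)C)c(O)c2c(=O)c(CC=C(C)C)c(-c3cc(OCOC)c(OCOC)cc3OCOC)oc2c1CC=C(C)C | intermediate
18 | 5-hydroxy-7-methoxy-3,6,8-tris(3-methylbut-2-enyl)-2-(2,4,5-trihydroxyphenyl)chromen-4-one (no stereocentres) | COc1c(CC=C(C)C)c(O)c2c(=O)c(CC=C(C)C)c(-c3cc(O)c(O)cc3O)oc2c1CC=C(C)C | target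

**Step count**
Total: 10 steps. Longest linear sequence: 8 steps (steps 1, 2, 3, 4, 7, 8, 9, 10, from compound 1); the ring B branch is steps 5 and 6.

**Steps most likely to fail**

Step 4 (key step). The tertiary allyl C–O bonds may ionise, with loss of isoprene and return of the phenol, or the second shift may lag behind the first, so that material is lost before both prenyl groups sit on carbon. The fallback sets out from 1 and comes back at 9, and makes the two C–C bonds by direct ring alkylation. Treatment of 1 with prenyl bromide 15 (2.2 equiv) in 10% aqueous KOH at 0 °C is a known, if unselective, C-alkylation of a phloroglucinol phenoxide. After chromatography it should give 2,4,6-trihydroxy-3,5-bis(3-methylbut-2-enyl)acetophenone F1. Methylation of its 4-hydroxyl, the most acidic one and the only one para to the acetyl group, with Me2SO4 (1 equiv) and K2CO3 in acetone would then return to 9.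

Step 2. After the first etherification the remaining hydroxyl is hydrogen-bonded to the acetyl group, and the second etherification may stall there. The fallback sets out from 2 and comes back at 7, and never asks for alkylation of a last, chelated hydroxyl. One equivalent of 3 under the same copper catalysis should give 2-hydroxy-4-methoxy-6-(2-methylbut-3-yn-2-yloxy)acetophenone F2. Partial hydrogenation over lead-poisoned Pd/CaCO3 gives 2-hydroxy-4-methoxy-6-(2-methylbut-3-en-2-yloxy)acetophenone F3. Heating F3 in PhNEt2 gives 2,6-dihydroxy-4-methoxy-3-(3-methylbut-2-enyl)acetophenone F4 by a single ortho-Claisen shift. F4 again has one hydroxyl that is not flanked by a prenyl group, and etherification of that oxygen with 3 gives 2-hydroxy-4-methoxy-3-(3-methylbut-2-enyl)-6-(2-methylbut-3-yn-2-yloxy)acetophenone F5. Partial hydrogenation of F5 gives 7, which the conditions of step 4 carry on to 9.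

Step 9. Alkylation may go to an enol or phenoxide oxygen or twice at carbon, or the base may close ring C before the prenyl group is in place, which would end in a 3-unsubstituted flavone. The fallback sets out from 9 and comes back at 16, and puts the prenyl group on before the acyl transfer. Compound 9 is converted with LiN(SiMe3)2 (3.3 equiv) in THF at −78 °C into its bis-phenoxide enolate. Alkylation at the enolate carbon with 15 (1.0 equiv) gives 1-[2,6-dihydroxy-4-methoxy-3,5-bis(3-methylbut-2-enyl)phenyl]-5-methylhex-4-en-1-one F6. Esterification of F6 with acid 12 (DCC, DMAP) gives 2-(5-methylhex-4-enoyl)-3-hydroxy-5-methoxy-4,6-bis(3-methylbut-2-enyl)phenyl 2,4,5-tris(methoxymethoxy)benzoate F7. Baker–Venkataraman acyl transfer of F7 with LiN(SiMe3)2 then delivers 16 directly.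

**Further compounds**
F1 | step 4 | 2,4,6-trihydroxy-3,5-bis(3-methylbut-2-enyl)acetophenone | CC(=O)c1c(O)c(CC=C(C)C)c(O)c(CC=C(C)C)c1O
F2 | step 2 | 2-hydroxy-4-methoxy-6-(2-methylbut-3-yn-2-yloxy)acetophenone | CC(=O)c1c(O)cc(OC)cc1OC(C)(C)C#C
F3 | step 2 | 2-hydroxy-4-methoxy-6-(2-methylbut-3-en-2-yloxy)acetophenone | CC(=O)c1c(O)cc(OC)cc1OC(C)(C)C=C
F4 | step 2 | 2,6-dihydroxy-4-methoxy-3-(3-methylbut-2-enyl)acetophenone | CC(=O)c1c(O)cc(OC)c(CC=C(C)C)c1O
F5 | step 2 | 2-hydroxy-4-methoxy-3-(3-methylbut-2-enyl)-6-(2-methylbut-3-yn-2-yloxy)acetophenone | CC(=O)c1c(O)c(CC=C(C)C)c(OC)cc1OC(C)(C)C#C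
F6 | step 9 | 1-[2,6-dihydroxy-4-methoxy-3,5-bis(3-methylbut-2-enyl)phenyl]-5-methylhex-4-en-1-one | CC(C)=CCCC(=O)c1c(O)c(CC=C(C)C)c(OC)c(CC=C(C)C)c1O
F7 | step 9 | 2-(5-methylhex-4-enoyl)-3-hydroxy-5-methoxy-4,6-bis(3-methylbut-2-enyl)phenyl 2,4,5-tris(methoxymethoxy)benzoate | CC(C)=CCCC(=O)c1c(O)c(CC=C(C)C)c(OC)c(CC=C(C)C)c1OC(=O)c1cc(OCOC)c(OCOC)cc1OCOC
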